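The data are simulated with constants of no real substance, noise included.

**The product.** The product here is a mixture of left-handed product and right-handed product, so I reckon each hand separately.

- west: left-handed substrate 20 mM; right-handed substrate 20 mM; partner 4 equiv; racemization catalyst 9.4 mol%; run made earlier
- flask: left-handed substrate 20 mM; partner 4.00 equiv; racemization catalyst 4.7 mol%; right-handed substrate 20 mM; time 10 d
west run (percent of the left-handed substrate and right-handed substrate together charged)

| time / h | left-handed product / % | right-handed product / % | left-handed substrate / % |
|---|---|---|---|
| 2.50 | 54.1 | 3.0 | 0.6 |
| 8.00 | 55.1 | 6.0 | 0 |
| 15.0 | 55.7 | 7.5 | 0 |
| 20.0 | 55.7 | 8.7 | 0.1 |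
| 30.0 | 54.9 | 9.0 | 0.5 |
| 40.0 | 54.7 | 8.9 | 0 |
| 50.0 | 56.0 | 8.8 | 0 |

(scatter of a reading: 0.5 percentage points)
* left-handed product and right-handed product together, in percent of the left-handed substrate and right-handed substrate charged together, at 10 d
* excess of left-handed product over right-handed product in the product at 10 d
* whether the exchange between left-handed substrate and right-handed substrate keeps pace with the reaction: how far the product's excess at 10 d gets from its value without exchange to its value with instant exchange (above 80% keeps pace, below 20% hardly takes part, else lags behind)
- partner is single-handed; left-handed substrate and right-handed substrate are mirror images of each other, charged as a racemate, each of them at the stated concentration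
- the earlier runs were read with a standard deviation of 0.5 percentage points
- an excess is below zero if the other one leads
- no earlier run changes the charge of racemization catalyst; that part of a forecast is a guess
- the handed part of partner does not stay in what it makes, so the products of the two hands are mirror images too

**Left hand.** In the west run the last readings of left-handed product average 55.2%, which is 5.2 percentage points above the left-handed substrate charged. I guess that this crossover scales with catalyst, so this flask, with half the loading, reaches 52.6%.

**Surplus share.** Each left-handed product takes one partner, so the west run has 57.9 mM of partner charged beyond what its left-handed product took, and I call this its surplus. If that surplus decays first-order while right-handed substrate is taken as constant, integrating the slow rate gives rate constant times right-handed substrate times lifetime times surplus, a fixed fraction of the surplus. The late right-handed product averages 8.90%, so I read 6.15%: this is the surplus share, the right-handed product formed per partner left over after the left-handed product (a branching ratio).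

**This flask.** Its surplus of 59.0 mM gives 9.06% right-handed product, hence a yield of 61.7% and an excess of 70.6%.

**Weak link.** The share is read from readings that end at 50.0 h, but the question stands at 10 d. A creep of 0.5 points between 30.0 h and 50.0 h can hide in the scatter, and carried forward at that pace it adds 4.7 points of right-handed product. So I commit to an excess between 58.5% and that flat figure.

**The forecast.** It gives a yield of 62.5% and an excess of 69%, says that exchange hardly takes part, and holds that “the partner or its active form seems to expire”. It names one excess where I commit to a span.

**The flask.** This flask gives a yield of 66.0% and an excess of 59.7%, and its exchange hardly takes part, at 9.0% of the way.

    partner + left-handed substrate → left-handed product (k = 51.0 /M/h)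
    partner + right-handed substrate → right-handed product (k = 0.460 /M/h)
    left-handed substrate + racemization catalyst ⇌ right-handed substrate + racemization catalyst, rate k3*[racemization catalyst]*[left-handed substrate] forward; the back reaction follows from the equilibrium constant (k = 90.0 /M/h)
    partner ⇌ dormant form (K = 3.30, k = 0.0430 /h)
    partner → decomposed reagent (k = 0.0690 /h)
    partner + racemization catalyst → spent catalyst (k = 20.0 /M/h)

**Share again.** At 10 d this flask holds 52.7% left-handed product, against the forecast's 52.8, and 13.3% right-handed product, against its 9.5. Its surplus share is 9.02%, above the west reading. At 10 d the neighbour, charged with 2.40 equiv of partner, holds 60.3% left-handed product, so its surplus is 23.9 mM, and that share predicts 5.38% right-handed product. The neighbour holds 5.40%, at an excess of 83.6%.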